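(The readings are simulated on assumed constants; scatter was added.)

**Two ratios.** Side product over target after 50.0 h is 0.110 in Thursday's run and 0.648 in Sunday's run, whose substrate concentration is 6.14 times higher. So you suspect that the split moves with concentration.

the same everywhere: free catalyst 0.34 mol%

| charge | substrate | reagent | remark | time |
|---|---|---|---|---|
| Thursday's | 0.14 M | 1.1 equiv | run made earlier |  |
| Sunday's | 0.86 M | 1.1 equiv | run made earlier |  |
| autumn | 0.12 M | 1.10 equiv |  | 2.0 d |
| dusk | 0.60 M | 1.10 equiv |  | 2.0 d |
| dawn | 0.23 M | 1.10 equiv |  | 2.0 d |
| midnight | 0.30 M | 1.10 equiv |  | 2.0 d |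

| run | time / h | target / % | side product / % |
|---|---|---|---|
| Thursday's | 4.00 | 6.9 | 0 |
| Thursday's | 12.0 | 11.1 | 1.5 |
| Thursday's | 20.0 | 18.0 | 0 |
| Thursday's | 30.0 | 25.4 | 1.5 |
| Thursday's | 50.0 | 37.4 | 4.1 |
| Sunday's | 10.0 | 9.2 | 0 |
| Sunday's | 20.0 | 15.4 | 0.7 |
| Sunday's | 30.0 | 18.8 | 3.7 |
| Sunday's | 40.0 | 18.9 | 8.9 |
| Sunday's | 50.0 | 21.0 | 13.6 |

(each reading ± 1 percentage point)

- ranking by share of target in all that became target or side product, from high to low, at 2.0 d (autumn / dusk / dawn / midnight)
- the share of target in all that became target or side product of the flask you put first, at 2.0 d
- the share of target in all that became target or side product of the flask you put last, at 2.0 d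

**Target's lifetime.** Side product appears late, so treat it as lost target. Late in Sunday's run you read 42.4 h as the lifetime of target against loss: target fraction over side product gained per hour. Assume it scales inversely with substrate concentration times target fraction.

**First doubt.** Thursday's run, read directly, gives 242 h, and scaling gives 166 h. But that reading rests on a gain of 2.6 percentage points, from two readings each good to 1 point. The two don't separate.

**Counting lifetimes.** Divide the run time by the final lifetime. With target rising steadily, side product over target is a third of this count. With target flat, it is the whole count. Which applies? The runs give factors of 0.305 for Thursday's and 0.522 for Sunday's.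

**Your estimate.** Borrow Thursday's target and factor for autumn, which gives a target share, the selectivity, of 91.7%. Borrow Sunday's for dusk, which gives 69.7%. Dusk is the shakier figure, since its target is borrowed from a more concentrated run.

**The forecast.** It ranks autumn > dawn > midnight > dusk, with 90% (86% to 94%) first and 67% (60% to 74%) last. Its ground: “Share falls steadily as concentration rises, which places dawn and midnight between them.”

**The result.** The flasks rank autumn > dawn > midnight > dusk, from 89.6% down to 66.3%. The order held, and both values fell within the forecast's ranges.

    reagent + free catalyst → catalyst intermediate A (k = 3500 M⁻¹ h⁻¹)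
    substrate + catalyst intermediate A → catalyst intermediate B (k = 130 M⁻¹ h⁻¹)
    catalyst intermediate B ⇌ released group + catalyst intermediate C (K = 0.140 M, k = 140 h⁻¹)
    catalyst intermediate C → free catalyst + target (k = 3.80 h⁻¹)
    target + released group → side product (k = 0.140 M⁻¹ h⁻¹)

**A neighbour.** Autumn ends with 36.5% target and 4.26% side product, a count of 0.289 and a factor of 0.404. Its neighbour, charged with 0.85 mol% of free catalyst, reaches 65.4% target, so its count is 0.518. Autumn's factor then gives a target share of 82.7%. The neighbour stands at 79.5%, with 16.8% side product.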